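I wanted one ratio. The questions ask for one share at different times, and that share follows from the isomer of the product per target, so I needed neither curve by itself.

| flask | starting material | protic impurity | remark | time |
|---|---|---|---|---|
| north-west | 1.6 M | 0.80 M | run made earlier |  |
| north-east | 1.6 M | 1.2 M | run made earlier |  |
| flask | 1.6 M | 1.60 M |  | 2.5 h |

| run | time / min | target / % | isomer of the product / % |
|---|---|---|---|
| north-west | 20.0 | 52 | 0 |
| north-west | 40.0 | 66 | 2 |
| north-west | 60.0 | 73 | 3 |
| north-west | 80.0 | 74 | 3 |
| north-west | 90.0 | 73 | 0 |
| north-west | 120 | 74 | 4 |
| north-east | 10.0 | 29 | 0 |
| north-east | 15.0 | 41 | 3 |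
| north-east | 25.0 | 53 | 2 |
| north-east | 40.0 | 64 | 4 |
| north-east | 80.0 | 71 | 5 |
| north-east | 120 | 73 | 1 |

(standard deviation of a reading: 1.5 percentage points)

- a reading or a percentage of target counts all its forms, free or not

- share of target in target plus isomer of the product at 30 s
- share of target in target plus isomer of the product at 8.0 min
- share of target in target plus isomer of the product at 2.5 h

I replaced the curves by their mean. The sum of the isomer readings of both runs over the sum of their target readings came to 3.63 %; this mean isomer ratio is a selectivity factor read from the runs.

Then I checked what the mean hid. Run against run, the ratio was 2.91 % in north-west and 4.53 % in north-east. Earlier rows against later rows, it was 3.18 % and 3.96 %. Each such ratio carried about 0.99 percentage points, so gaps of 1.6 points and 0.78 points stayed below 2 points. Neither stood clear of the scatter.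

I committed to 96.5 % at each asked time, with the later and earlier rows giving 96.2 % to 96.9 %. That was a bet, since 30 s lies before any reading and this flask holds more impurity than either run.

The forecast gave 96 %, 96 % and 95.7 %, holding that “the ratio is roughly constant in time”, and my last figure stood above its own.

The flask gave 96.6 %, 96.5 % and 96.6 %.

    crystals ⇌ target, rate k1*(cs1 - [target]) while solid is left; crystals form when [target] > cs1 (solubility = 34.0 mM, k = 3.52 /min)
    2 starting material → self-condensation product (k = 0.00335 /M/min)
    starting material + protic impurity → quenched substrate (k = 0.00678 /M/min)
    starting material ⇌ target (K = 2.70, k = 0.0402 /min)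
    starting material ⇌ isomer of the product (K = 2.00, k = 0.00143 /min)

In the flask at 2.50 h, the mean isomer ratio times 69.4 % of target gave 2.52 % of isomer, and the flask held 2.42 %. The neighbour flask was charged with 0.96 M of protic impurity, its other charges and time as in the recipe. It ended with 75.0 % of target, more than the flask. The same ratio times that target gave 2.72 % of isomer, and the neighbour flask held 2.60 %. Its share at 2.50 h was 96.6 %.

(The runs stem from a simulated flask from invented constants; scatter was added.)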